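Ring C of the chromanone is disconnected at three bonds around the vicinal pair C4a/C8a of ring A: C4a–C4, C8a–O1 and O1–C2. The key step exploits the fact that ring A carries the acyl carbon C4 on C4a and the ether oxygen O1 on the neighbouring C8a, with the C5 oxygen next to C4a polarising a C4a–C8a aryne. In one operation a fluoride-released aryne inserts into the C–O bond of an enantiopure trans-glycidate carboxylate and the liberated C8a phenoxide opens the epoxide at the benzylic carbon, closing ring C and setting C2 (C3 comes from the glycidate). Precursors: an ortho-silyl aryl triflate of ring A and the potassium glycidate bearing ring B.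

Key step: step 9

Assumption: the D-fructose-derived diacetate ketone is taken to epoxidise (E)-cinnamates to (2S,3R)-glycidates (same facial sense as for trans-β-methylstyrene), so its L-series enantiomer is specified in step 7; locants O1 to C8a follow chroman-4-one numbering.

Step 1
Reactants: 1 2,3-dihydroxy-4-methoxybenzaldehyde
Product: 2 2,3-bis(benzyloxy)-4-methoxybenzaldehyde
Conditions: BnBr, K2CO3, DMF, 60 °C
Reagents that add atoms: benzyl bromide, BrCc1ccccc1
Why: Williamson etherification of both phenols, the chelated 2-hydroxyl needing the mild heating, while the aldehyde is inert to carbonate.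

Step 2
Reactants: 2 2,3-bis(benzyloxy)-4-methoxybenzaldehyde
Product: 4 2,3-bis(benzyloxy)-4-methoxyphenol, via aryl formate 3 (not isolated)
Conditions: mCPBA, CH2Cl2, 0 °C to rt; then K2CO3 (cat.), MeOH, rt
Reagents that add atoms: 3-chloroperoxybenzoic acid, OOC(=O)c1cccc(Cl)c1
Why: Baeyer–Villiger (Dakin-type) oxidation in which the electron-rich aryl group, carrying ortho- and para-alkoxy substituents, migrates in preference to hydride to give formate 3, which mild methanolysis converts into the phenol without touching the benzyl ethers.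

Step 3
Reactants: 4 2,3-bis(benzyloxy)-4-methoxyphenol
Product: 5 2,3-bis(benzyloxy)-6-bromo-4-methoxyphenol
Conditions: NBS, iPr2NH (cat.), CH2Cl2, −78 to 0 °C
Reagents that add atoms: N-bromosuccinimide, BrN1C(=O)CCC1=O
Why: Electrophilic aromatic bromination in which the amine–NBS pair delivers bromine ortho to the free hydroxyl, whose only open ortho site is C6 (C2 carries a benzyloxy group and the para position a methoxy group), so a single regioisomer is expected.

Step 4
Reactants: 5 2,3-bis(benzyloxy)-6-bromo-4-methoxyphenol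
Product: 9 2,3-bis(benzyloxy)-4-methoxy-6-(trimethylsilyl)phenyl trifluoromethanesulfonate, via silyl ether 6 (not isolated), via aryllithium 7 (not isolated), via lithium phenoxide 8 (not isolated)
Conditions: HMDS, THF, reflux, then evaporation; n-BuLi, THF, −100 to −80 °C; Tf2O, −100 °C to rt
Reagents that add atoms: hexamethyldisilazane, C[Si](C)(C)N[Si](C)(C)C; trifluoromethanesulfonic anhydride, O=S(=O)(OS(=O)(=O)C(F)(F)F)C(F)(F)F
Why: O-silylation followed by bromine–lithium exchange (faster at −100 °C than deprotonation of the benzylic ether CH2 groups) triggers an anionic 1,3 oxygen-to-carbon silyl shift (retro-Brook rearrangement) to lithium phenoxide 8, which Tf2O traps as the triflate.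

Step 5
Reactants: 10 3-hydroxy-4,5-dimethoxybenzaldehyde
Product: 11 3-(benzyloxy)-4,5-dimethoxybenzaldehyde
Conditions: BnBr, K2CO3, DMF, rt
Reagents that add atoms: benzyl bromide, BrCc1ccccc1
Why: Williamson etherification of the single phenol, giving the only group on ring B that the final hydrogenolysis will remove.

Step 6
Reactants: 11 3-(benzyloxy)-4,5-dimethoxybenzaldehyde; 12 triethyl phosphonoacetate
Product: 13 ethyl (2E)-3-[3-(benzyloxy)-4,5-dimethoxyphenyl]prop-2-enoate
Conditions: NaH, THF, 0 °C to rt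
Reagents that add atoms: triethyl phosphonoacetate (12), CCOC(=O)CP(=O)(OCC)OCC
Why: Horner–Wadsworth–Emmons olefination in which the stabilised phosphonate anion adds reversibly and the anti-oxaphosphetane collapses to the (E)-cinnamate.

Step 7
Reactants: 13 ethyl (2E)-3-[3-(benzyloxy)-4,5-dimethoxyphenyl]prop-2-enoate
Product: 14 ethyl (2R,3S)-3-[3-(benzyloxy)-4,5-dimethoxyphenyl]oxirane-2-carboxylate
Conditions: 4,5-di-O-acetyl-1,2-O-isopropylidene-β-L-erythro-2,3-hexodiulo-2,6-pyranose (30 mol%), KHSO5 (as 2KHSO5·KHSO4·K2SO4), NaHCO3, Bu4NHSO4 (cat.), MeCN/aq. disodium ethylenediaminetetraacetate, 0 °C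
Reagents that add atoms: potassium peroxymonosulfate, [K+].[O-]S(=O)(=O)OO
Why: Shi-type asymmetric epoxidation in which the dioxirane formed from the chiral ketone and KHSO5 transfers oxygen through a spiro transition state to one enantioface of the (E)-olefin; syn addition keeps the trans geometry, the L-series ketone is the one expected to give the (2R,3S)-epoxide, and the diacetate ketone is chosen because its dioxirane is electrophilic enough for cinnamate esters.

Step 8
Reactants: 14 ethyl (2R,3S)-3-[3-(benzyloxy)-4,5-dimethoxyphenyl]oxirane-2-carboxylate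
Product: 15 potassium (2R,3S)-3-[3-(benzyloxy)-4,5-dimethoxyphenyl]oxirane-2-carboxylate
Conditions: KOH (1.0 equiv), EtOH, 0 °C; salt filtered and dried in vacuo
Reagents that add atoms: potassium hydroxide, [K+].[OH-]
Why: Ester saponification by acyl–oxygen cleavage in which the potassium salt precipitates from ethanol, so the decarboxylation-prone free 3-arylglycidic acid is never formed, neither stereocentre is touched at 0 °C, and recrystallisation of the salt should allow enrichment of the enantiomer if needed.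

Step 9
Reactants: 9 2,3-bis(benzyloxy)-4-methoxy-6-(trimethylsilyl)phenyl trifluoromethanesulfonate; 15 potassium (2R,3S)-3-[3-(benzyloxy)-4,5-dimethoxyphenyl]oxirane-2-carboxylate
Product: 20 (2R,3R)-5,6-bis(benzyloxy)-2-[3-(benzyloxy)-4,5-dimethoxyphenyl]-3-hydroxy-7-methoxy-2,3-dihydro-4H-chromen-4-one, via aryne 16 (not isolated), via aryl anion 17 (not isolated), via benzoxetene alkoxide 18 (not isolated), via acylphenoxide 19 (not isolated)
Conditions: KF, 18-crown-6, THF, 0 °C to rt (9 added slowly to 15, 1.3 equiv), then 50 °C; AcOH quench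
Reagents that add atoms: none
Why: Proposed new method: fluoride removes the silyl group of 9 and triflate leaves to give aryne 16; the carboxylate oxygen of 15 adds at C8a, the aryne carbon remote from the C5 benzyloxy group, so that the charge builds at C4a beside that inductively withdrawing oxygen, aryl anion 17 attacks its own ester carbonyl (4-exo-trig, an anionic Fries-type oxygen-to-carbon acyl shift) and benzoxetene alkoxide 18 opens to acylphenoxide 19. The closest known reaction type is the fluoride-mediated insertion of arynes into the C–O bond of carboxylic acids giving ortho-hydroxyaryl ketones, merged with the known closure of 2'-hydroxychalcone epoxides to trans-dihydroflavonols; the glycidate salt as acid partner and the epoxide capture in the same flask are the untested elements. Ring C closes by 6-endo-tet attack of the C8a phenoxide oxygen of 19 on the benzylic epoxide carbon. The new stereocentre C2 is set by SN2 inversion at that carbon under control of the epoxide configuration (3S in 15 becomes 2R), while C3 carries over the 2R centre of the glycidate unchanged, so the trans-epoxide maps onto the 2,3-trans (2R,3R) product. The step needs oxygen at C8a and not at C4a (secured by the polarisation of the 3-alkoxyaryne by the C5 benzyloxy group), acyl transfer and not protonation of 17 (secured by a salt without acidic hydrogen in dry THF in place of acetonitrile) and 6-endo and not 5-exo opening (secured by the benzylic carbon activated by ring B through its 4-methoxy group and by the carbonyl group, which retards SN2 at the alpha carbon as in the C3-selective openings of 3-arylglycidates). Slow addition of 9 to an excess of 15 keeps the aryne concentration low so that 19 and the C3 alkoxide of 20 are not arylated.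

Step 10
Reactants: 20 (2R,3R)-5,6-bis(benzyloxy)-2-[3-(benzyloxy)-4,5-dimethoxyphenyl]-3-hydroxy-7-methoxy-2,3-dihydro-4H-chromen-4-one
Product: 21 (2R,3R)-5,6-bis(benzyloxy)-2-[3-(benzyloxy)-4,5-dimethoxyphenyl]-3,7-dimethoxy-2,3-dihydro-4H-chromen-4-one
Conditions: Me3OBF4, 1,8-bis(dimethylamino)naphthalene, 4 Å MS, CH2Cl2, 0 °C to rt
Reagents that add atoms: trimethyloxonium tetrafluoroborate, C[O+](C)C.F[B-](F)(F)F
Why: O-alkylation of the neutral C3 hydroxyl (the only free hydroxyl, all phenols being benzylated) by a hard oxonium electrophile with a non-nucleophilic amine as acid scavenger; no alkoxide, enolate or oxidising metal oxide is involved, so C2 and C3 should keep their configuration and ring C should neither open nor dehydrogenate.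

Step 11
Reactants: 21 (2R,3R)-5,6-bis(benzyloxy)-2-[3-(benzyloxy)-4,5-dimethoxyphenyl]-3,7-dimethoxy-2,3-dihydro-4H-chromen-4-one
Product: 22 (2R,3R)-5,6-dihydroxy-2-(3-hydroxy-4,5-dimethoxyphenyl)-3,7-dimethoxy-2,3-dihydro-4H-chromen-4-one
Conditions: H2 (1 atm), Pd/C (10 wt%), EtOAc/MeOH, rt
Reagents that add atoms: none
Why: Heterogeneous hydrogenolysis of the three aryl benzyl ethers; the methyl ethers, the aryl ketone and the cyclic C2–O1 ether react far more slowly and should survive when hydrogen uptake is stopped at three equivalents, and no stereocentre is affected.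

Compound list
1 | 2,3-dihydroxy-4-methoxybenzaldehyde | COc1ccc(C=O)c(O)c1O | starting material
2 | 2,3-bis(benzyloxy)-4-methoxybenzaldehyde | COc1ccc(C=O)c(OCc2ccccc2)c1OCc1ccccc1 | intermediate
3 | 2,3-bis(benzyloxy)-4-methoxyphenyl formate | COc1ccc(OC=O)c(OCc2ccccc2)c1OCc1ccccc1 | intermediate (not isolated)
4 | 2,3-bis(benzyloxy)-4-methoxyphenol | COc1ccc(O)c(OCc2ccccc2)c1OCc1ccccc1 | intermediate
5 | 2,3-bis(benzyloxy)-6-bromo-4-methoxyphenol | COc1cc(Br)c(O)c(OCc2ccccc2)c1OCc1ccccc1 | intermediate
6 | [2,3-bis(benzyloxy)-6-bromo-4-methoxyphenoxy]trimethylsilane | COc1cc(Br)c(O[Si](C)(C)C)c(OCc2ccccc2)c1OCc1ccccc1 | intermediate (not isolated)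
7 | {3,4-bis(benzyloxy)-5-methoxy-2-[(trimethylsilyl)oxy]phenyl}lithium | COc1cc([Li])c(O[Si](C)(C)C)c(OCc2ccccc2)c1OCc1ccccc1 | intermediate (not isolated)
8 | lithium 2,3-bis(benzyloxy)-4-methoxy-6-(trimethylsilyl)phenoxide | [Li+].[O-]c1c([Si](C)(C)C)cc(OC)c(OCc2ccccc2)c1OCc1ccccc1 | intermediate (not isolated)
9 | 2,3-bis(benzyloxy)-4-methoxy-6-(trimethylsilyl)phenyl trifluoromethanesulfonate | COc1cc([Si](C)(C)C)c(OS(=O)(=O)C(F)(F)F)c(OCc2ccccc2)c1OCc1ccccc1 | intermediate
10 | 3-hydroxy-4,5-dimethoxybenzaldehyde | COc1cc(C=O)cc(O)c1OC | starting material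
11 | 3-(benzyloxy)-4,5-dimethoxybenzaldehyde | COc1cc(C=O)cc(OCc2ccccc2)c1OC | intermediate
12 | triethyl phosphonoacetate | CCOC(=O)CP(=O)(OCC)OCC | starting material
13 | ethyl (2E)-3-[3-(benzyloxy)-4,5-dimethoxyphenyl]prop-2-enoate | CCOC(=O)/C=C/c1cc(OCc2ccccc2)c(OC)c(OC)c1 | intermediate
14 | ethyl (2R,3S)-3-[3-(benzyloxy)-4,5-dimethoxyphenyl]oxirane-2-carboxylate | CCOC(=O)[C@@H]1O[C@H]1c1cc(OCc2ccccc2)c(OC)c(OC)c1 | intermediate
15 | potassium (2R,3S)-3-[3-(benzyloxy)-4,5-dimethoxyphenyl]oxirane-2-carboxylate | [K+].[O-]C(=O)[C@@H]1O[C@H]1c1cc(OCc2ccccc2)c(OC)c(OC)c1 | intermediate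
16 | 3,4-bis(benzyloxy)-5-methoxy-1,2-didehydrobenzene (aryne, triple bond between future C4a and C8a) | COC1=CC#CC(OCc2ccccc2)=C1OCc1ccccc1 | intermediate (not isolated)
17 | potassium salt of the C2 aryl anion of 3,4-bis(benzyloxy)-5-methoxyphenyl (2R,3S)-3-[3-(benzyloxy)-4,5-dimethoxyphenyl]oxirane-2-carboxylate (carbanion at future C4a) | [K+].COc1cc(OC(=O)[C@@H]2O[C@H]2c2cc(OCc3ccccc3)c(OC)c(OC)c2)[c-]c(OCc2ccccc2)c1OCc1ccccc1 | intermediate (not isolated)
18 | potassium 3,4-bis(benzyloxy)-2-{(2R,3S)-3-[3-(benzyloxy)-4,5-dimethoxyphenyl]oxiran-2-yl}-5-methoxy-2H-1-benzoxet-2-olate | [K+].COc1cc2OC([O-])([C@@H]3O[C@H]3c3cc(OCc4ccccc4)c(OC)c(OC)c3)c2c(OCc2ccccc2)c1OCc1ccccc1 | intermediate (not isolated)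
19 | potassium 3,4-bis(benzyloxy)-2-{[(2R,3S)-3-[3-(benzyloxy)-4,5-dimethoxyphenyl]oxiran-2-yl]carbonyl}-5-methoxyphenolate | [K+].COc1cc([O-])c(C(=O)[C@@H]2O[C@H]2c2cc(OCc3ccccc3)c(OC)c(OC)c2)c(OCc2ccccc2)c1OCc1ccccc1 | intermediate (not isolated)
20 | (2R,3R)-5,6-bis(benzyloxy)-2-[3-(benzyloxy)-4,5-dimethoxyphenyl]-3-hydroxy-7-methoxy-2,3-dihydro-4H-chromen-4-one | COc1cc2c(c(OCc3ccccc3)c1OCc1ccccc1)C(=O)[C@H](O)[C@@H](c1cc(OCc3ccccc3)c(OC)c(OC)c1)O2 | intermediate
21 | (2R,3R)-5,6-bis(benzyloxy)-2-[3-(benzyloxy)-4,5-dimethoxyphenyl]-3,7-dimethoxy-2,3-dihydro-4H-chromen-4-one | COc1cc2c(c(OCc3ccccc3)c1OCc1ccccc1)C(=O)[C@H](OC)[C@@H](c1cc(OCc3ccccc3)c(OC)c(OC)c1)O2 | intermediate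
22 | (2R,3R)-5,6-dihydroxy-2-(3-hydroxy-4,5-dimethoxyphenyl)-3,7-dimethoxy-2,3-dihydro-4H-chromen-4-one | COc1cc2c(c(O)c1O)C(=O)[C@H](OC)[C@@H](c1cc(O)c(OC)c(OC)c1)O2 | target

Total step count: 11 steps.
Longest linear sequence: 7 steps (steps 1–4, 9, 10, 11; the branch through steps 5–8 is equally long).

Steps most likely to fail

Step 9. The aryl anion may be protonated before the acyl shift (plain O-arylation). The phenoxide may open the epoxide 5-exo at the carbon next to the carbonyl, a mode that the C5 substituent is known to encourage. The product anions may also be arylated by further aryne. The fallback uses known chemistry only; it sets out from 9, takes ring B from aldehyde 11, and returns at 20.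
- Aryne 16 released from 9 is inserted into the C–O bond of acetic acid (CsF, THF, 125 °C, sealed tube) with the same regiochemistry, giving 1-[2,3-bis(benzyloxy)-6-hydroxy-4-methoxyphenyl]ethan-1-one F1.
- MOMCl and iPr2NEt convert this into 1-[2,3-bis(benzyloxy)-4-methoxy-6-(methoxymethoxy)phenyl]ethan-1-one F2.
- Claisen–Schmidt condensation with 11 (KOH, EtOH) gives (2E)-1-[2,3-bis(benzyloxy)-4-methoxy-6-(methoxymethoxy)phenyl]-3-[3-(benzyloxy)-4,5-dimethoxyphenyl]prop-2-en-1-one F3.
- Juliá–Colonna epoxidation (poly-L-leucine, urea–H2O2, DBU, THF) gives [2,3-bis(benzyloxy)-4-methoxy-6-(methoxymethoxy)phenyl]{(2R,3S)-3-[3-(benzyloxy)-4,5-dimethoxyphenyl]oxiran-2-yl}methanone F4.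
- HCl in MeOH removes the methoxymethyl group, and the freed phenol closes ring C 6-endo at the benzylic carbon under acid catalysis to give 20.

Step 7. Oxygen transfer from the dioxirane to the electron-poor cinnamate may be slower than decay of the ketone catalyst, leaving low conversion, or the facial selectivity may fall short. The fallback sets out from 13 and returns at 15.
- Reduction with iBu2AlH (CH2Cl2, −78 °C) gives (2E)-3-[3-(benzyloxy)-4,5-dimethoxyphenyl]prop-2-en-1-ol F5.
- Sharpless asymmetric epoxidation (Ti(OiPr)4, L-(+)-diethyl tartrate, tBuOOH, 4 Å MS, CH2Cl2, −20 °C) is hydroxyl-directed and so independent of olefin electrophilicity; it gives {(2S,3S)-3-[3-(benzyloxy)-4,5-dimethoxyphenyl]oxiran-2-yl}methanol F6.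
- Buffered oxidation (2,2,6,6-tetramethylpiperidine-1-oxyl cat., NaOCl cat., NaClO2, pH 6.7 phosphate, MeCN) gives (2R,3S)-3-[3-(benzyloxy)-4,5-dimethoxyphenyl]oxirane-2-carboxylic acid F7. The change of descriptor at C2 is a priority change only.
- The acid is kept cold and converted at once with KHCO3 into 15.

Step 10. The hindered C3 hydroxyl, hydrogen-bonded to the C4 carbonyl, may alkylate incompletely. Long exposure to the amine base could start enolisation with epimerisation at C3 or opening of the O1–C2 bond. The fallback goes from 20 directly to 21 and replaces base-buffered alkylation by acid catalysis, under which the 2,3-trans arrangement is the thermodynamic one: methyl 2,2,2-trichloroacetimidate with catalytic TfOH in CH2Cl2/cyclohexane transfers the methyl group to the hydroxyl. This detour makes no new compound (F0).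

Further compounds
F1 | step 9 | 1-[2,3-bis(benzyloxy)-6-hydroxy-4-methoxyphenyl]ethan-1-one | COc1cc(O)c(C(C)=O)c(OCc2ccccc2)c1OCc1ccccc1
F2 | step 9 | 1-[2,3-bis(benzyloxy)-4-methoxy-6-(methoxymethoxy)phenyl]ethan-1-one | COCOc1cc(OC)c(OCc2ccccc2)c(OCc2ccccc2)c1C(C)=O
F3 | step 9 | (2E)-1-[2,3-bis(benzyloxy)-4-methoxy-6-(methoxymethoxy)phenyl]-3-[3-(benzyloxy)-4,5-dimethoxyphenyl]prop-2-en-1-one | COCOc1cc(OC)c(OCc2ccccc2)c(OCc2ccccc2)c1C(=O)/C=C/c1cc(OCc2ccccc2)c(OC)c(OC)c1
F4 | step 9 | [2,3-bis(benzyloxy)-4-methoxy-6-(methoxymethoxy)phenyl]{(2R,3S)-3-[3-(benzyloxy)-4,5-dimethoxyphenyl]oxiran-2-yl}methanone | COCOc1cc(OC)c(OCc2ccccc2)c(OCc2ccccc2)c1C(=O)[C@@H]1O[C@H]1c1cc(OCc2ccccc2)c(OC)c(OC)c1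
F5 | step 7 | (2E)-3-[3-(benzyloxy)-4,5-dimethoxyphenyl]prop-2-en-1-ol | OC/C=C/c1cc(OCc2ccccc2)c(OC)c(OC)c1
F6 | step 7 | {(2S,3S)-3-[3-(benzyloxy)-4,5-dimethoxyphenyl]oxiran-2-yl}methanol | OC[C@@H]1O[C@H]1c1cc(OCc2ccccc2)c(OC)c(OC)c1
F7 | step 7 | (2R,3S)-3-[3-(benzyloxy)-4,5-dimethoxyphenyl]oxirane-2-carboxylic acid | OC(=O)[C@@H]1O[C@H]1c1cc(OCc2ccccc2)c(OC)c(OC)c1
F0 | step 10 | none | none
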